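## The problem

Target 25 is a trans-fused hydroazulene. A cyclopentane (C1–C5) shares the C1–C5 bond with a cycloheptane (C1, C10, C9, C8, C7, C6, C5); C1 is the methyl-bearing quaternary ring-fusion carbon, C2 and C3 are CH2, C4 is the isopropyl carbinol, C5 is the ring-fusion CH, C6 carries the benzoate, C7 is CH2, C8 (methyl) and C9 are the epoxide carbons and C10 is CH2. In this numbering the six stereocentres are 1R,4R,5S,6S,8R,9S. The C1 methyl and the C4 hydroxyl lie on one face (called β here); H5, the C6 benzoate and the epoxide oxygen lie on the other (α), so the C4 and C6 oxygens are 1,3-anti. C4 is a fully substituted carbinol that is best bought, but with an oxygen substituent on one face and an isopropyl group on the other it cannot be trusted to control the remote quaternary C1, so a relay is needed. Once C1 is fixed, its methyl group can steer reagents to the α face at C5/C6 and at C8/C9. The fragile parts are the trisubstituted epoxide (it faces the free C4 hydroxyl across the ring and would open under acid), the benzoate (strong base, hydride, organometallics) and the tertiary carbinol (ionisation), so epoxidation comes last and benzoylation late. The feature that invites the key step is that C1 lies two bonds from the oxidised C9 and is bonded to C5, which carries the oxygenated C6: C10=C9–O–C6–C5=C1 is an allyl vinyl ether, and because C7–C8 ties C6 to C9 it can be held as a 2-methylenetetrahydrofuran. A [3,3] shift of that ether makes the seven-membered ring and the quaternary centre together, moves the stereochemical problem from C1 to the secondary carbinol C6, and leaves a C5=C6 alkene from which H5 and the C6 oxygen can be added.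

## Retrosynthesis

**Epoxide last (25 ⇒ 24).** The two C–O bonds of the oxirane are cut first, because no later reagent (acid, fluoride, palladium hydride) should meet the epoxide. Alkene 24 has one stereocentre pair fewer. The forward step asks a buffered peracid to approach the C8=C9 alkene from the α face, away from the C1 methyl group.

**C8=C9 alkene from a C9 ketone (24 ⇒ 23 ⇒ 22 ⇒ 21).** The O–Si bond on C4 is cut (23), then the C9–H bond is traced to an enol triflate 22 and this to ketone 21. The C9 carbonyl is what the key step leaves behind and C8 already carries its methyl group, so an enol triflate toward the more substituted side followed by reduction gives the alkene directly. Dehydration of a C9 alcohol would leave the direction of elimination less controlled. The forward reaction must enolise toward C8 rather than C10 without a strong base that would attack the benzoate.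

**Benzoate, C6 oxygen and H5 from the C5=C6 alkene (21 ⇒ 20 ⇒ 19 ⇒ 17 ⇒ 16).** The acyl C–O bond is cut, then the C6–O and C5–H bonds together (a syn hydroboration), with the ketone masked as dioxolane 17. Enone-free ketone 16 has only the C1 and C4 centres that matter (C8 is erased later). The forward hydroboration must place boron on C6 and hydrogen on C5 from the α face; benzoylation must precede ketal removal so that a free C6 hydroxyl never faces the C9 ketone across the ring.

**Key disconnection (16 ⇒ 15).** The C1–C10 bond is cut and the C6–O bond restored, a retro-Claisen that contracts the cycloheptenone to the 2-methylene-5-(cyclopentenyl)tetrahydrofuran 15. Cutting a ring-fusion bond (C1–C5 or C5–C6) instead would require C1 to be set by induction from C4, which is unreliable. Here the quaternary stereocentre is exchanged for a secondary carbinol centre at C6, and the ring tether allows only one productive geometry. The forward reaction needs heat and a clean suprafacial shift at a fully substituted alkene terminus.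

**Enol ether from a lactone, lactone from a homoallylic alcohol (15 ⇒ 14 ⇒ 11 ⇒ 9).** The C9=C10 bond is cut to lactone 14 (carbonyl methylenation). The lactone is opened to diol 11, and the primary hydroxyl is traced to the terminal alkene of 9. A one-step zinc-mediated 2-(alkoxycarbonyl)allylation of aldehyde 6 would reach a lactone faster, but it would leave C6 to the weak bias of the C4 centre. The three-step passage through 9 lets a chiral reagent set C6 instead. C8 is formed without control, which does not matter.

**C6–C7 bond (9 ⇒ 6 + 7).** Cutting C6–C7 gives enal 6 and the 2-methylallyl nucleophile 7. The forward reaction is an allylboration with a chiral borane, which must override the resident C4 centre and give the (S)-carbinol.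

**Cyclopentene from the chiral pool (6 ⇒ 4 ⇒ 2 ⇒ 1).** The C1=C5 bond is cut (aldol condensation) to keto aldehyde 4, which is the ozonolysis product of cyclohexene 2, the silyl ether of (S)-terpinen-4-ol 1. All seven ring and substituent carbons of the cyclopentene, the C6 aldehyde carbon and the C4 configuration come from 1. The forward aldol must use the aldehyde as the nucleophile and must not expel the β-silyloxy group.

## Roads not taken

**Alternative 1:** silicon-tethered radical annulation from the C4 oxygen. The cut removes C5–C6 and C1–C10 together, with C6 delivered from a silicon atom bound to the C4 oxygen. In the forward step Bu3SnH would generate an α-silyl radical at C6, which adds to C5 of a cyclopentene; the resulting C1 radical closes on C10 of an allyl sulfone and expels the sulfonyl radical, giving the oxasilolane-bridged hydroazulene A1.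
- Merits: two C–C bonds and the seven-membered ring form in one operation. The tether forces C6 onto the face of the C4 oxygen, so H5 ends up α without relying on the face selectivity of an intermolecular hydroboration. The C6–Si bond becomes C6–OH with retention (Tamao–Fleming oxidation). The C8=C9 alkene arrives in place, so the enol triflate regiochemistry of the chosen plan does not arise. In these three respects this road is better.
- Weak points: C1 must bond to C10 on the face opposite the chain that has just been attached at C5, a trans ring closure for which the tethered chain is poorly placed; the easier cis closure gives the wrong C1 epimer. A hindered tertiary radical closing a seven-membered ring also competes poorly with hydrogen transfer from the tin hydride.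
- Comparison: the chosen plan sets against this that C1 is fixed by a stereospecific suprafacial shift from a carbinol set by reagent control, and that it uses no stoichiometric tin.

**Alternative 2:** hydroxyl-directed cyclopropanation as the source of the angular methyl group. The cut is the C1–methyl bond, seen as a CH2 added across a tetrasubstituted C1=C5 alkene and later cleaved from C5. In the forward step Et2Zn/CH2I2 would cyclopropanate the bicyclic allylic alcohol on the face of the C4 hydroxyl to give tricycle A2.
- Merits: directed cyclopropanation of an allylic alcohol is among the most dependable face-selective reactions. It would place the future methyl carbon cis to the C4 hydroxyl with higher fidelity than a thermal rearrangement at 185 °C, and it needs no acid-labile enol ether.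
- Weak points: the step builds no ring of the skeleton and no skeletal bond, so a hydroazulene with a tetrasubstituted ring-fusion alkene and the C6 stereocentre must be made first by other means. The cyclopropane of A2 must then be opened at C5–CH2 and not at C1–CH2 without a carbonyl group to direct it. H5 must end up on the face opposite the bond that is broken, which reductive openings do not usually deliver. A cyclopropyl carbinol is also prone to cationic ring opening.
- Comparison: the chosen plan builds the ring, the quaternary centre and the alkene handle for H5 in one step, at the price of a less predictable hydroboration face.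

**Alternative 3:** Heck, carbonylation and acylpalladation cascade. The cut removes C1–C5, C9–C10 and C8–C9 at once. In the forward step zerovalent palladium (from Pd(OAc)2 and a bisphosphine) would insert into a C5–Br bond; the alkenylpalladium adds to C1=C10, CO inserts, the acylpalladium adds to a terminal vinyl group and β-hydride elimination gives the methylene enone A3.
- Merits: this is the most convergent road, with three C–C bonds and both rings from one acyclic precursor. The exocyclic enone of A3 also offers a regiospecific passage to the C8=C9 alkene (1,2-reduction, then reductive allylic transposition), cleaner than the enol triflate step of the chosen plan. If the cascade worked, the route would be shorter.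
- Weak points: C1 is created in the first carbopalladation under control only of the C4 centre across the forming five-membered ring, whose two substituents differ little in size, so the C1/C4 relationship is uncertain. Seven-membered acylpalladation is slow and competes with capture or decarbonylation of the acylpalladium. The precursor needs an acyclic, enantiopure C4 carbinol and a geometrically defined bromoalkene, neither of which the chiral pool supplies.
- Comparison: the chosen plan forms only one bond in its key step, but every step is of a known type and C1 is fixed by chirality transfer.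

Key step: step 8

Remarks on the chemistry: (S)-(+)-terpinen-4-ol (1) and a solution of 2-methylallylmagnesium chloride (7) are taken as purchased; the enantiomeric purity of 1 should be confirmed before use. C8 is carried as a mixture of epimers from 11 to 21 and is erased in 22. Skeleton numbers C1–C10 are those defined in "The problem".

## Route

Step 1
Reactants: 1 (S)-terpinen-4-ol
Product: 2 (S)-4-(tert-butyldimethylsilyloxy)-4-isopropyl-1-methylcyclohexene
Conditions: TBSOTf, 2,6-lutidine, CH2Cl2, 0 °C → rt
Reagents that add atoms: tert-butyldimethylsilyl trifluoromethanesulfonate, CC(C)(C)[Si](C)(C)OS(=O)(=O)C(F)(F)F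
Why: Silylation of a hindered tertiary alcohol with a silyl triflate and a hindered pyridine base; the ether prevents lactol formation and retro-aldol cleavage of the keto aldehyde of step 2 and later shields the β face; no stereocentre is touched.

Step 2
Reactants: 2 (S)-4-(tert-butyldimethylsilyloxy)-4-isopropyl-1-methylcyclohexene
Product: 4 (S)-3-(tert-butyldimethylsilyloxy)-3-isopropyl-6-oxoheptanal, via ozonide 3 (not isolated)
Conditions: O3, CH2Cl2, −78 °C; then PPh3, −78 °C → rt
Reagents that add atoms: ozone, [O-][O+]=O
Why: Ozonolysis of the only alkene with reductive work-up; the trisubstituted ring alkene gives the methyl ketone (C1) and the aldehyde (future C6) on one chain, and C4 is not involved.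

Step 3
Reactants: 4 (S)-3-(tert-butyldimethylsilyloxy)-3-isopropyl-6-oxoheptanal
Product: 6 (R)-5-(tert-butyldimethylsilyloxy)-5-isopropyl-2-methylcyclopent-1-ene-1-carbaldehyde, via aldol adduct 5 (not isolated)
Conditions: Bn2NH·CF3CO2H (cat.), PhMe, 50 °C
Reagents that add atoms: none
Why: Intramolecular aldol condensation under secondary-amine catalysis: the aldehyde enamine (C5) adds to the methyl ketone (C1) in a 5-exo closure and dehydration gives the tetrasubstituted enal; the amine salt makes the aldehyde the nucleophile, so the cyclopentenecarbaldehyde rather than an acetylcyclopentene results; C4 is untouched.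

Step 4
Reactants: 6 (R)-5-(tert-butyldimethylsilyloxy)-5-isopropyl-2-methylcyclopent-1-ene-1-carbaldehyde; 7 2-methylallylmagnesium chloride
Product: 9 (S)-1-[(R)-5-(tert-butyldimethylsilyloxy)-5-isopropyl-2-methylcyclopent-1-en-1-yl]-3-methylbut-3-en-1-ol, via borinate 8 (not isolated)
Conditions: (−)-Ipc2BOMe [from (+)-α-pinene], 7, Et2O, −78 → 0 °C; then 6, −78 °C → rt; then NaOH, H2O2
Reagents that add atoms: none
Why: Brown asymmetric methallylboration through a chair-like six-membered transition state; the borane derived from (+)-α-pinene delivers the 2-methylallyl group to the si face of the aldehyde, which sets C6 as S under reagent control, and only 1,2-addition is possible.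

Step 5
Reactants: 9 (S)-1-[(R)-5-(tert-butyldimethylsilyloxy)-5-isopropyl-2-methylcyclopent-1-en-1-yl]-3-methylbut-3-en-1-ol
Product: 11 (4S)-4-[(R)-5-(tert-butyldimethylsilyloxy)-5-isopropyl-2-methylcyclopent-1-en-1-yl]-2-methylbutane-1,4-diol (both C2 epimers), via bis-boron adduct 10 (not isolated)
Conditions: 9-BBN (2.5 equiv), THF, 0 °C → rt; then NaOH, H2O2, 0 °C
Reagents that add atoms: hydrogen peroxide, OO
Why: Anti-Markovnikov hydroboration–oxidation; 9-BBN reacts with the 1,1-disubstituted alkene and leaves the tetrasubstituted cyclopentene untouched; the new centre (skeleton C8) is formed without control and is erased later.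

Step 6
Reactants: 11 (4S)-4-[(R)-5-(tert-butyldimethylsilyloxy)-5-isopropyl-2-methylcyclopent-1-en-1-yl]-2-methylbutane-1,4-diol
Product: 14 (5S)-5-[(R)-5-(tert-butyldimethylsilyloxy)-5-isopropyl-2-methylcyclopent-1-en-1-yl]-3-methyldihydrofuran-2(3H)-one (both C3 epimers), via hydroxy aldehyde 12 (not isolated), via lactol 13 (not isolated)
Conditions: TEMPO (cat.), PhI(OAc)2, CH2Cl2, rt
Reagents that add atoms: none
Why: Oxidative lactonisation of a 1,4-diol: the oxoammonium salt oxidises the primary alcohol much faster than the hindered secondary one, the hydroxy aldehyde closes to the five-membered lactol, and this is oxidised to the lactone; C6 keeps its configuration because its C–O bond is not broken.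

Step 7
Reactants: 14 (5S)-5-[(R)-5-(tert-butyldimethylsilyloxy)-5-isopropyl-2-methylcyclopent-1-en-1-yl]-3-methyldihydrofuran-2(3H)-one
Product: 15 (5S)-5-[(R)-5-(tert-butyldimethylsilyloxy)-5-isopropyl-2-methylcyclopent-1-en-1-yl]-3-methyl-2-methylenetetrahydrofuran (both C3 epimers)
Conditions: Cp2TiMe2, PhMe, 70 °C, dark; filtration through basic alumina
Reagents that add atoms: dimethyltitanocene, C[Ti](C)(C1C=CC=C1)C1C=CC=C1
Why: Petasis methylenation of a lactone carbonyl to the exocyclic enol ether; the non-basic titanium methylidene does not enolise the lactone or touch the silyl ether, and the acid-sensitive product is kept on basic supports.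

Step 8
Reactants: 15 (5S)-5-[(R)-5-(tert-butyldimethylsilyloxy)-5-isopropyl-2-methylcyclopent-1-en-1-yl]-3-methyl-2-methylenetetrahydrofuran
Product: 16 (1R,4R)-4-(tert-butyldimethylsilyloxy)-4-isopropyl-1,8-dimethylbicyclo[5.3.0]dec-5-en-9-one (skeleton numbering; both C8 epimers)
Conditions: PhMe, Et3N (cat.), sealed base-washed tube, 185 °C
Reagents that add atoms: none
Why: Thermal [3,3]-sigmatropic (Claisen) rearrangement of the allyl vinyl ether C10=C9–O–C6–C5=C1: the C1–C10 bond forms as the C6–O bond breaks, and the C9 carbonyl and the C5=C6 alkene appear in the same event. The closest known reaction type is the Claisen ring expansion of 2-methylene-5-vinyltetrahydrofurans to cyclohept-4-enones. The seven-membered carbocycle is closed by this sigmatropic bond formation while the five-membered ether opens, a net two-carbon ring expansion that must pass through a boat-like transition state because C7–C8 ties the two ends of the ether together. The only new stereocentre, C1, is controlled by C6: the shift is suprafacial on the C6–C5=C1 unit and only the rotamer about C5–C6 that turns C7 toward C1 (the one leading to the ring-compatible cis alkene) lets C10 reach C1, so the (S)-configured C6 delivers C10 to the α face and leaves the methyl group β, cis to the C4 silyloxy group. The step needs this face selectivity and freedom from isomerisation of the exocyclic enol ether into the ring; the first is secured by the tether and the C6 configuration, the second by a base-washed vessel and a trace of amine. The C8 configuration has no influence and the silyl ether is a spectator.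

Step 9
Reactants: 16 (1R,4R)-4-(tert-butyldimethylsilyloxy)-4-isopropyl-1,8-dimethylbicyclo[5.3.0]dec-5-en-9-one
Product: 17 (1R,4R)-4-(tert-butyldimethylsilyloxy)-9,9-(ethylenedioxy)-4-isopropyl-1,8-dimethylbicyclo[5.3.0]dec-5-ene (skeleton numbering)
Conditions: TMSOCH2CH2OTMS, TMSOTf (cat.), CH2Cl2, −78 → −20 °C; then pyridine
Reagents that add atoms: 1,2-bis(trimethylsilyloxy)ethane, C[Si](C)(C)OCCO[Si](C)(C)C
Why: Noyori ketalisation of a moderately hindered ketone at low temperature, which leaves the silyl ether and the alkene alone; the ketone must be masked because borane would reduce it in step 10.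

Step 10
Reactants: 17 (1R,4R)-4-(tert-butyldimethylsilyloxy)-9,9-(ethylenedioxy)-4-isopropyl-1,8-dimethylbicyclo[5.3.0]dec-5-ene
Product: 19 (1R,4R,5S,6S)-4-(tert-butyldimethylsilyloxy)-9,9-(ethylenedioxy)-4-isopropyl-1,8-dimethylbicyclo[5.3.0]decan-6-ol (skeleton numbering), via alkylborane 18 (not isolated)
Conditions: BH3·THF, THF, 0 °C → rt; then NaOH, H2O2, 0 °C
Reagents that add atoms: hydrogen peroxide, OO
Why: Hydroboration–oxidation of the trisubstituted alkene: boron adds to the less substituted C6 and hydrogen to C5 in a syn four-centre addition from the α face, anti to the C1 methyl and the C4 silyloxy group that cover the β face (as with angularly methylated ring-fusion alkenes); this sets H5 and the C6 oxygen both α, makes the ring fusion trans, and oxidation retains the C6 configuration.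

Step 11
Reactants: 19 (1R,4R,5S,6S)-4-(tert-butyldimethylsilyloxy)-9,9-(ethylenedioxy)-4-isopropyl-1,8-dimethylbicyclo[5.3.0]decan-6-ol
Product: 20 (1R,4R,5S,6S)-4-(tert-butyldimethylsilyloxy)-9,9-(ethylenedioxy)-4-isopropyl-1,8-dimethylbicyclo[5.3.0]decan-6-yl benzoate (skeleton numbering)
Conditions: BzCl, pyridine, DMAP (cat.), CH2Cl2, rt
Reagents that add atoms: benzoyl chloride, O=C(Cl)c1ccccc1
Why: Acyl-transfer-catalysed esterification of the only free hydroxyl; the C6–O bond is not broken, so the configuration is kept, and the ester is in place before the ketone is released so that no transannular hemiketal can form.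

Step 12
Reactants: 20 (1R,4R,5S,6S)-4-(tert-butyldimethylsilyloxy)-9,9-(ethylenedioxy)-4-isopropyl-1,8-dimethylbicyclo[5.3.0]decan-6-yl benzoate
Product: 21 (1R,4R,5S,6S)-4-(tert-butyldimethylsilyloxy)-4-isopropyl-1,8-dimethyl-9-oxobicyclo[5.3.0]decan-6-yl benzoate (skeleton numbering)
Conditions: 2 M HCl, THF, rt
Reagents that add atoms: water, O
Why: Acid hydrolysis of the dioxolane; the hindered tertiary silyl ether and the benzoate tolerate dilute aqueous acid, and epimerisation at C8 is of no consequence.

Step 13
Reactants: 21 (1R,4R,5S,6S)-4-(tert-butyldimethylsilyloxy)-4-isopropyl-1,8-dimethyl-9-oxobicyclo[5.3.0]decan-6-yl benzoate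
Product: 22 (1R,4R,5S,6S)-4-(tert-butyldimethylsilyloxy)-4-isopropyl-1,8-dimethyl-9-(trifluoromethylsulfonyloxy)bicyclo[5.3.0]dec-8-en-6-yl benzoate (skeleton numbering)
Conditions: Tf2O, 2,6-di-tert-butyl-4-methylpyridine, CH2Cl2, 0 °C → rt
Reagents that add atoms: trifluoromethanesulfonic anhydride, O=S(=O)(OS(=O)(=O)C(F)(F)F)C(F)(F)F
Why: Enol triflate formation under non-enolate conditions: O-triflation of the ketone and proton loss under product-like control favour the more substituted C8=C9 isomer over removal of a neopentyl-type C10 hydrogen; no strong base meets the benzoate and the C8 stereocentre is erased.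

Step 14
Reactants: 22 (1R,4R,5S,6S)-4-(tert-butyldimethylsilyloxy)-4-isopropyl-1,8-dimethyl-9-(trifluoromethylsulfonyloxy)bicyclo[5.3.0]dec-8-en-6-yl benzoate
Product: 23 (1R,4R,5S,6S)-4-(tert-butyldimethylsilyloxy)-4-isopropyl-1,8-dimethylbicyclo[5.3.0]dec-8-en-6-yl benzoate (skeleton numbering)
Conditions: Pd(OAc)2 (cat.), PPh3, HCO2H, Bu3N, DMF, 60 °C
Reagents that add atoms: none
Why: Palladium-catalysed formate reduction of an enol triflate: zerovalent palladium inserts into the C9–O bond, formate exchange and loss of CO2 give the alkenylpalladium hydride, and reductive elimination places hydrogen on C9 without moving the double bond or touching the ester.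

Step 15
Reactants: 23 (1R,4R,5S,6S)-4-(tert-butyldimethylsilyloxy)-4-isopropyl-1,8-dimethylbicyclo[5.3.0]dec-8-en-6-yl benzoate
Product: 24 (1R,4R,5S,6S)-4-hydroxy-4-isopropyl-1,8-dimethylbicyclo[5.3.0]dec-8-en-6-yl benzoate (skeleton numbering)
Conditions: HF·pyridine, pyridine, THF, 0 °C → rt
Reagents that add atoms: none
Why: Fluoride cleavage of the silyl ether under buffered conditions that leave the benzoate and the trisubstituted alkene alone; it is done before epoxidation so that the epoxide never meets fluoride or acid.

Step 16
Reactants: 24 (1R,4R,5S,6S)-4-hydroxy-4-isopropyl-1,8-dimethylbicyclo[5.3.0]dec-8-en-6-yl benzoate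
Product: 25 (1R,4R,5S,6S,8R,9S)-8,9-epoxy-4-hydroxy-4-isopropyl-1,8-dimethylbicyclo[5.3.0]decan-6-yl benzoate (skeleton numbering; the target)
Conditions: mCPBA, NaHCO3, CH2Cl2, 0 °C
Reagents that add atoms: 3-chloroperoxybenzoic acid, O=C(OO)c1cccc(Cl)c1
Why: Prilezhaev epoxidation of the electron-rich trisubstituted alkene; the peracid should approach the α face, away from the C1 methyl group that sits over the β face two bonds from C9, which sets C8 (R) and C9 (S) in one syn addition, and the bicarbonate buffer protects the epoxide from acid.

## Compound list

1 | (S)-terpinen-4-ol | CC(C)[C@]1(O)CCC(C)=CC1 | starting material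
2 | (S)-4-(tert-butyldimethylsilyloxy)-4-isopropyl-1-methylcyclohexene | CC(C)[C@]1(O[Si](C)(C)C(C)(C)C)CCC(C)=CC1 | intermediate
3 | ozonide (1,2,4-trioxolane) of 2, mixture at the trioxolane carbons | CC(C)[C@]1(O[Si](C)(C)C(C)(C)C)CCC2(C)OOC(C1)O2 | intermediate (not isolated)
4 | (S)-3-(tert-butyldimethylsilyloxy)-3-isopropyl-6-oxoheptanal | CC(C)[C@](CC=O)(O[Si](C)(C)C(C)(C)C)CCC(C)=O | intermediate
5 | (5R)-5-(tert-butyldimethylsilyloxy)-2-hydroxy-5-isopropyl-2-methylcyclopentane-1-carbaldehyde, mixture at C1 and C2 | CC(C)[C@]1(O[Si](C)(C)C(C)(C)C)CCC(C)(O)C1C=O | intermediate (not isolated)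
6 | (R)-5-(tert-butyldimethylsilyloxy)-5-isopropyl-2-methylcyclopent-1-ene-1-carbaldehyde | CC(C)[C@]1(O[Si](C)(C)C(C)(C)C)CCC(C)=C1C=O | intermediate
7 | 2-methylallylmagnesium chloride | C=C(C)C[Mg]Cl | starting material
8 | diisopinocampheylborinate of 9 (O–B(Ipc)2 on the C6 oxygen) | CC(C)[C@]1(O[Si](C)(C)C(C)(C)C)CCC(C)=C1[C@@H](OB([C@@H]1C[C@@H]2C[C@H]([C@H]1C)C2(C)C)[C@@H]1C[C@@H]2C[C@H]([C@H]1C)C2(C)C)CC(C)=C | intermediate (not isolated)
9 | (S)-1-[(R)-5-(tert-butyldimethylsilyloxy)-5-isopropyl-2-methylcyclopent-1-en-1-yl]-3-methylbut-3-en-1-ol | CC(C)[C@]1(O[Si](C)(C)C(C)(C)C)CCC(C)=C1[C@@H](O)CC(C)=C | intermediate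
10 | adduct of 9 with two 9-BBN units (O-borinate at C6, primary alkylborane at C9), C8 epimers | CC(C)[C@]1(O[Si](C)(C)C(C)(C)C)CCC(C)=C1[C@@H](OB1C2CCCC1CCC2)CC(C)CB1C2CCCC1CCC2 | intermediate (not isolated)
11 | (4S)-4-[(R)-5-(tert-butyldimethylsilyloxy)-5-isopropyl-2-methylcyclopent-1-en-1-yl]-2-methylbutane-1,4-diol, C2 epimers | CC(C)[C@]1(O[Si](C)(C)C(C)(C)C)CCC(C)=C1[C@@H](O)CC(C)CO | intermediate
12 | (4S)-4-hydroxy-4-[(R)-5-(tert-butyldimethylsilyloxy)-5-isopropyl-2-methylcyclopent-1-en-1-yl]-2-methylbutanal, C2 epimers | CC(C)[C@]1(O[Si](C)(C)C(C)(C)C)CCC(C)=C1[C@@H](O)CC(C)C=O | intermediate (not isolated)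
13 | (5S)-5-[(R)-5-(tert-butyldimethylsilyloxy)-5-isopropyl-2-methylcyclopent-1-en-1-yl]-3-methyltetrahydrofuran-2-ol, mixture at C2 and C3 | CC(C)[C@]1(O[Si](C)(C)C(C)(C)C)CCC(C)=C1[C@@H]1CC(C)C(O)O1 | intermediate (not isolated)
14 | (5S)-5-[(R)-5-(tert-butyldimethylsilyloxy)-5-isopropyl-2-methylcyclopent-1-en-1-yl]-3-methyldihydrofuran-2(3H)-one, C3 epimers | CC(C)[C@]1(O[Si](C)(C)C(C)(C)C)CCC(C)=C1[C@@H]1CC(C)C(=O)O1 | intermediate
15 | (5S)-5-[(R)-5-(tert-butyldimethylsilyloxy)-5-isopropyl-2-methylcyclopent-1-en-1-yl]-3-methyl-2-methylenetetrahydrofuran, C3 epimers | CC(C)[C@]1(O[Si](C)(C)C(C)(C)C)CCC(C)=C1[C@@H]1CC(C)C(=C)O1 | intermediate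
16 | (1R,4R)-4-(tert-butyldimethylsilyloxy)-4-isopropyl-1,8-dimethylbicyclo[5.3.0]dec-5-en-9-one (skeleton numbering), C8 epimers | CC(C)[C@]1(O[Si](C)(C)C(C)(C)C)CC[C@]2(C)CC(=O)C(C)CC=C21 | intermediate
17 | 9,9-ethylenedioxy ketal of 16 | CC(C)[C@]1(O[Si](C)(C)C(C)(C)C)CC[C@]2(C)CC3(OCCO3)C(C)CC=C21 | intermediate
18 | C6 alkylborane from 17 (drawn as the monoalkylborane; H5 α, boron α) | CC(C)[C@]1(O[Si](C)(C)C(C)(C)C)CC[C@]2(C)CC3(OCCO3)C(C)C[C@H](B)[C@H]21 | intermediate (not isolated)
19 | (1R,4R,5S,6S)-4-(tert-butyldimethylsilyloxy)-9,9-(ethylenedioxy)-4-isopropyl-1,8-dimethylbicyclo[5.3.0]decan-6-ol (skeleton numbering) | CC(C)[C@]1(O[Si](C)(C)C(C)(C)C)CC[C@]2(C)CC3(OCCO3)C(C)C[C@H](O)[C@H]21 | intermediate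
20 | benzoate of 19 | CC(C)[C@]1(O[Si](C)(C)C(C)(C)C)CC[C@]2(C)CC3(OCCO3)C(C)C[C@H](OC(=O)c3ccccc3)[C@H]21 | intermediate
21 | (1R,4R,5S,6S)-4-(tert-butyldimethylsilyloxy)-4-isopropyl-1,8-dimethyl-9-oxobicyclo[5.3.0]decan-6-yl benzoate (skeleton numbering), C8 epimers | CC(C)[C@]1(O[Si](C)(C)C(C)(C)C)CC[C@]2(C)CC(=O)C(C)C[C@H](OC(=O)c3ccccc3)[C@H]21 | intermediate
22 | C8=C9 enol triflate of 21 | CC(C)[C@]1(O[Si](C)(C)C(C)(C)C)CC[C@]2(C)CC(OS(=O)(=O)C(F)(F)F)=C(C)C[C@H](OC(=O)c3ccccc3)[C@H]21 | intermediate
23 | (1R,4R,5S,6S)-4-(tert-butyldimethylsilyloxy)-4-isopropyl-1,8-dimethylbicyclo[5.3.0]dec-8-en-6-yl benzoate (skeleton numbering) | CC(C)[C@]1(O[Si](C)(C)C(C)(C)C)CC[C@]2(C)CC=C(C)C[C@H](OC(=O)c3ccccc3)[C@H]21 | intermediate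
24 | (1R,4R,5S,6S)-4-hydroxy-4-isopropyl-1,8-dimethylbicyclo[5.3.0]dec-8-en-6-yl benzoate (skeleton numbering) | CC(C)[C@]1(O)CC[C@]2(C)CC=C(C)C[C@H](OC(=O)c3ccccc3)[C@H]21 | intermediate
25 | (1R,4R,5S,6S,8R,9S)-8,9-epoxy-4-hydroxy-4-isopropyl-1,8-dimethylbicyclo[5.3.0]decan-6-yl benzoate (skeleton numbering; epoxide oxygen α, C1 methyl and C4 hydroxyl β) | CC(C)[C@]1(O)CC[C@]2(C)C[C@@H]3O[C@]3(C)C[C@H](OC(=O)c3ccccc3)[C@H]21 | target

## Step count and least certain steps

Total: 16 steps. Longest linear sequence: 16 steps (1 → 25); 7 enters at step 4.

**Step 8 (key step).** The most likely failure is isomerisation of the exocyclic enol ether into the ring by traces of acid at the temperature required, because bond formation at a fully substituted alkene terminus through a boat-like transition state is slow; the isomerised ether cannot rearrange. Fallback: set out from 15 and promote the same reorganisation with iBu3Al in CH2Cl2 at −78 °C → rt. The aluminium reagent should trigger the C1–C10/C6–O exchange at low temperature and reduce the aluminium-bound ketone by β-hydride transfer, giving the C9 carbinol F1. Oxidation of the C9 carbinol F1 with Dess–Martin periodinane returns to the route at 16.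

**Step 3.** The most likely failure is loss of the silyloxy group by β-elimination from the aldehyde enamine, or closure in the other direction (ketone enol onto the aldehyde), because the nucleophilic carbon is flanked by the quaternary C4. Fallback: change the order of protection. Set out from 1: ozonolysis with PPh3 work-up gives the hydroxy keto aldehyde F2, in which hydroxide is a far poorer leaving group than a silanolate. The same amine-salt aldol condensation gives the hydroxy enal F3. Silylation of the hydroxy enal F3 with TBSOTf and 2,6-lutidine returns to the route at 6.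

**Step 4.** The most likely failure is slow addition with eroded face selectivity, because the aldehyde sits between a quaternary carbon and a methyl-bearing alkene carbon and the C4 centre may oppose the reagent. Fallback: set out from 6 and add 7 directly (THF, −78 °C) to give 9 together with its C6 epimer F4. Dess–Martin oxidation of the mixture gives the dienyl ketone F5. Corey–Bakshi–Shibata reduction of the dienyl ketone F5 with catecholborane and (R)-2-methyl-CBS-oxazaborolidine, the cyclopentenyl group acting as the large substituent, returns to the route at 9.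

**Step 10.** The most likely failure is poor facial selectivity: the α face carries the C4 isopropyl group and the fold of the seven-membered ring, so borane may add partly from the β face and give the cis-fused isomer. Fallback: set C5 under thermodynamic control and C6 by a directed reduction.
- Set out from the alcohol mixture obtained from 17 and oxidise it with Dess–Martin periodinane to the C6 ketone F6.
- Bu4NF in THF removes the silyl group and, being basic, equilibrates the centre next to the ketone to the trans-fused hydroxy ketone F7, in which C6 avoids the C4 isopropyl group and can hydrogen-bond to the C4 hydroxyl.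
- Saksena–Evans reduction with Me4NBH(OAc)3 delivers hydride from the boron bound to the β-oriented C4 oxygen and gives the 1,3-anti diol F8 with the C6 hydroxyl α.
- Benzoylation of the only secondary hydroxyl gives the hydroxy benzoate F9.
- TBSOTf and 2,6-lutidine return to the route at 20.

**Step 13.** The most likely failure is formation of a mixture of enol triflate regioisomers, because proton loss toward C8 and toward C10 may compete. Fallback: fix the regiochemistry on an isolable silyl enol ether under equilibrating conditions. Set out from 21; Me3SiCl, NaI and hexamethyldisilazane give the more substituted trimethylsilyl enol ether F10. CsF and PhNTf2 in DME convert the trimethylsilyl enol ether F10 into 22, where the route is rejoined.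

**Step 16.** The most likely failure is attack of the peracid on the β face, or acid-induced opening of the epoxide by the C4 hydroxyl across the ring. Fallback: the halohydrin route, which reverses the facial outcome of a direct epoxidation. Set out from 24; N-bromosuccinimide in aqueous THF forms the bromonium ion on the more accessible face and water opens it at the tertiary C8 from the other side. If the accessible face is β, the product is the bromohydrin F11 (C8 hydroxyl α, C9 bromine β). DBU in PhMe closes the bromohydrin F11 with inversion at C9 to the α-epoxide 25.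

## Further compounds

F1 | step 8 | (1R,4R)-4-(tert-butyldimethylsilyloxy)-4-isopropyl-1,8-dimethylbicyclo[5.3.0]dec-5-en-9-ol (skeleton numbering; C8 and C9 epimers) | CC(C)[C@]1(O[Si](C)(C)C(C)(C)C)CC[C@]2(C)CC(O)C(C)CC=C21
F2 | step 3 | (S)-3-hydroxy-3-isopropyl-6-oxoheptanal | CC(C)[C@@](O)(CC=O)CCC(C)=O
F3 | step 3 | (R)-5-hydroxy-5-isopropyl-2-methylcyclopent-1-ene-1-carbaldehyde | CC(C)[C@]1(O)CCC(C)=C1C=O
F4 | step 4 | (R)-1-[(R)-5-(tert-butyldimethylsilyloxy)-5-isopropyl-2-methylcyclopent-1-en-1-yl]-3-methylbut-3-en-1-ol (C6 epimer of 9) | CC(C)[C@]1(O[Si](C)(C)C(C)(C)C)CCC(C)=C1[C@H](O)CC(C)=C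
F5 | step 4 | 1-[(R)-5-(tert-butyldimethylsilyloxy)-5-isopropyl-2-methylcyclopent-1-en-1-yl]-3-methylbut-3-en-1-one | CC(C)[C@]1(O[Si](C)(C)C(C)(C)C)CCC(C)=C1C(=O)CC(C)=C
F6 | step 10 | (1R,4R)-4-(tert-butyldimethylsilyloxy)-9,9-(ethylenedioxy)-4-isopropyl-1,8-dimethylbicyclo[5.3.0]decan-6-one (skeleton numbering; C5 epimers) | CC(C)[C@]1(O[Si](C)(C)C(C)(C)C)CC[C@]2(C)CC3(OCCO3)C(C)CC(=O)C21
F7 | step 10 | (1R,4R,5R)-9,9-(ethylenedioxy)-4-hydroxy-4-isopropyl-1,8-dimethylbicyclo[5.3.0]decan-6-one (skeleton numbering; trans-fused, H5 α) | CC(C)[C@]1(O)CC[C@]2(C)CC3(OCCO3)C(C)CC(=O)[C@H]21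
F8 | step 10 | (1R,4R,5S,6S)-9,9-(ethylenedioxy)-4-isopropyl-1,8-dimethylbicyclo[5.3.0]decane-4,6-diol (skeleton numbering) | CC(C)[C@]1(O)CC[C@]2(C)CC3(OCCO3)C(C)C[C@H](O)[C@H]21
F9 | step 10 | (1R,4R,5S,6S)-9,9-(ethylenedioxy)-4-hydroxy-4-isopropyl-1,8-dimethylbicyclo[5.3.0]decan-6-yl benzoate (skeleton numbering) | CC(C)[C@]1(O)CC[C@]2(C)CC3(OCCO3)C(C)C[C@H](OC(=O)c3ccccc3)[C@H]21
F10 | step 13 | (1R,4R,5S,6S)-4-(tert-butyldimethylsilyloxy)-4-isopropyl-1,8-dimethyl-9-(trimethylsilyloxy)bicyclo[5.3.0]dec-8-en-6-yl benzoate (skeleton numbering) | CC(C)[C@]1(O[Si](C)(C)C(C)(C)C)CC[C@]2(C)CC(O[Si](C)(C)C)=C(C)C[C@H](OC(=O)c3ccccc3)[C@H]21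
F11 | step 16 | (1R,4R,5S,6S,8R,9R)-9-bromo-4,8-dihydroxy-4-isopropyl-1,8-dimethylbicyclo[5.3.0]decan-6-yl benzoate (skeleton numbering; C8 hydroxyl α, C9 bromine β) | CC(C)[C@]1(O)CC[C@]2(C)C[C@@H](Br)[C@](C)(O)C[C@H](OC(=O)c3ccccc3)[C@H]21
A1 | alternative 1 | oxasilolane-bridged hydroazulene (dimethylsilyl bridge from the C4 oxygen to C6, C8=C9 alkene) | CC(C)[C@@]12CC[C@]3(C)CC=C(C)C[C@H]([Si](C)(C)O1)[C@@H]23
A2 | alternative 2 | cyclopropane-bridged tricycle (CH2 across C1–C5, free C4 hydroxyl, C6 tert-butyldimethylsilyl ether, C8=C9 alkene) | CC(C)[C@]1(O)CC[C@@]23C[C@]21[C@H](O[Si](C)(C)C(C)(C)C)CC(C)=CC3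
A3 | alternative 3 | 4-(triethylsilyloxy)-4-isopropyl-1-methyl-8-methylenebicyclo[5.3.0]dec-5-en-9-one (skeleton numbering) | CC(C)[C@]1(O[Si](CC)(CC)CC)CC[C@]2(C)CC(=O)C(=C)CC=C21
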